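## Retrosynthetic overview

1. Target 33 ← acetylation, Luche reduction and a peracid step (epoxidation plus Baeyer–Villiger oxidation) from tricyclic dione 28, which carries a C2 ketone and a C14 acetyl group in place of the C14 acetate.
2. 28 ← furan triene 25 by furan photooxygenation to a cis-enedione and intramolecular Diels–Alder reaction. Enabling feature: the C11–C12 epoxide lies across ring A (C1, C10–C14) opposite the C1–C14 bond, so ring A is the oxide of a Diels–Alder cyclohexene (diene C10=C11–C12=C13, dienophile C1=C14). C1 and C10 are also the fusion atoms of ten-membered ring B (C1–C10), and the C2 carbinol with the C14 acetate (carried as acetyl) corresponds to a cis-enedione, which is a 3,5-dimethylfuran.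
3. 25 ← boron aldol (C6–C7) of aldehyde 12 with furyl enone 19, methylenation of C5, and OH → Cl at C6 with inversion.
4. 12 ← lactone-enolate aldol (C8–C9) of silyloxy lactone 6 (from (R)-β-methyl-γ-butyrolactone 4) with dienal 3, then redox transposition of the lactone.
5. Ring order: temporary lactone (steps 3–6) → lactone ring C (step 13) → rings A and B together (step 18) → epoxide (step 20).

Key step: step 18

Remark: atoms are numbered as in briaranes (ring A = C1, C10–C14; ring B = C1–C10; ring C = lactone C7, C8, C17, C19, O; C15, C18, C20 methyls; C16 exocyclic methylene), and compounds 1, 4, 13 and 15 are taken as purchasable.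

## Route

Step 1
Reactants: 1 (E)-3-methylpent-2-en-4-yn-1-ol
Product: 2 (E)-3-methylpenta-2,4-dien-1-ol
Conditions: H2 (1 atm), Pd/CaCO3 poisoned with Pb(OAc)2, quinoline, EtOAc, rt
Reagents that add atoms: none
Why: Lindlar semi-hydrogenation should reduce only the terminal alkyne to the vinyl group and leave the trisubstituted (E)-alkene untouched.

Step 2
Reactants: 2 (E)-3-methylpenta-2,4-dien-1-ol
Product: 3 (E)-3-methylpenta-2,4-dienal
Conditions: MnO2 (excess), CH2Cl2, rt
Reagents that add atoms: none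
Why: MnO2 oxidation of an allylic alcohol should stop at the conjugated aldehyde without E/Z isomerisation.

Step 3
Reactants: 4 (R)-4-methyldihydrofuran-2(3H)-one
Product: 5 (3R,4S)-3-hydroxy-4-methyldihydrofuran-2(3H)-one
Conditions: NaN(SiMe3)2, THF, −78 °C; 2-(phenylsulfonyl)-3-phenyloxaziridine, −78 °C; aq NH4Cl
Reagents that add atoms: 2-(phenylsulfonyl)-3-phenyloxaziridine, O=S(=O)(c1ccccc1)N1OC1c1ccccc1
Why: Enolate hydroxylation with an N-sulfonyloxaziridine should occur anti to the C17 methyl (trans product); this centre is erased again in step 5, only the oxygen matters.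

Step 4
Reactants: 5 (3R,4S)-3-hydroxy-4-methyldihydrofuran-2(3H)-one
Product: 6 (3R,4S)-4-methyl-3-(triethylsilyloxy)dihydrofuran-2(3H)-one
Conditions: Et3SiCl, imidazole, DMF, 0 °C to rt
Reagents that add atoms: chlorotriethylsilane, CC[Si](Cl)(CC)CC
Why: Standard silylation of a secondary alcohol.

Step 5
Reactants: 6 (3R,4S)-4-methyl-3-(triethylsilyloxy)dihydrofuran-2(3H)-one; 3 (E)-3-methylpenta-2,4-dienal
Product: 7 (3R,4S)-3-[(1S,2E)-1-hydroxy-3-methylpenta-2,4-dienyl]-4-methyl-3-(triethylsilyloxy)dihydrofuran-2(3H)-one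
Conditions: LiN(iPr)2, THF, −78 °C; 3; AcOH quench at −78 °C
Reagents that add atoms: none
Why: Aldol addition of the ring-locked tetrasubstituted lactone enolate should take the aldehyde on the face anti to the C17 methyl (sets C8), and the chair Zimmerman–Traxler transition state should place O8 (cis to the enolate oxygen) syn to the new O9 (sets C9); the cold quench prevents silyl migration.

Step 6
Reactants: 7 aldol lactone
Product: 8 (3R,4S)-3-[(1S,2E)-1-(tert-butyldimethylsilyloxy)-3-methylpenta-2,4-dienyl]-4-methyl-3-(triethylsilyloxy)dihydrofuran-2(3H)-one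
Conditions: tBuMe2SiOTf, 2,6-lutidine, CH2Cl2, −78 to 0 °C
Reagents that add atoms: tert-butyldimethylsilyl trifluoromethanesulfonate, CC(C)(C)[Si](C)(C)OS(=O)(=O)C(F)(F)F
Why: Silyl triflate silylation of the hindered secondary C9 alcohol.

Step 7
Reactants: 8 bis-silyl lactone
Product: 9 (2R,3S,4E)-3-(tert-butyldimethylsilyloxy)-2-[(2S)-1-hydroxypropan-2-yl]-N-methoxy-N,5-dimethyl-2-(triethylsilyloxy)hepta-4,6-dienamide
Conditions: MeNH(OMe)·HCl, AlMe3, CH2Cl2, 0 °C to rt; Rochelle salt work-up
Reagents that add atoms: N,O-dimethylhydroxylamine hydrochloride, CNOC.Cl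
Why: Aluminium amide aminolysis (Weinreb amide formation) should open the lactone at C7 and free the primary C19 alcohol without touching the stereocentres.

Step 8
Reactants: 9 Weinreb amide alcohol
Product: 11 methyl (2R,3R,4S,5E)-4-(tert-butyldimethylsilyloxy)-3-[methoxy(methyl)carbamoyl]-2,6-dimethyl-3-(triethylsilyloxy)octa-5,7-dienoate, via carboxylic acid 10 (not isolated)
Conditions: TEMPO (cat.), PhI(OAc)2, MeCN/pH 7 buffer, rt; then Me3SiCHN2, MeOH/toluene, 0 °C
Reagents that add atoms: water, O; trimethylsilyldiazomethane, C[Si](C)(C)C=[N+]=[N-]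
Why: Nitroxyl-catalysed oxidation takes the primary alcohol to the acid under neutral conditions (no C17 epimerisation, diene tolerated) and diazoalkane esterification gives the methyl ester.

Step 9
Reactants: 11 amide ester
Product: 12 methyl (2R,3R,4S,5E)-4-(tert-butyldimethylsilyloxy)-3-formyl-2,6-dimethyl-3-(triethylsilyloxy)octa-5,7-dienoate
Conditions: Cp2Zr(H)Cl (1.5 equiv), THF, rt, 15 min; silica
Reagents that add atoms: none
Why: Hydrozirconation-type reduction of a tertiary (Weinreb) amide to the aldehyde should be faster than reaction with the ester or the diene, so a short contact time is used.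

Step 10
Reactants: 13 2,4-dimethylfuran
Product: 14 3,5-dimethylfuran-2-carbaldehyde
Conditions: POCl3, DMF, 0 °C to rt; aq NaOAc
Reagents that add atoms: N,N-dimethylformamide, CN(C)C=O; water, O
Why: Vilsmeier–Haack formylation should occur at the only free α-position of the furan.

Step 11
Reactants: 15 hydroxyacetone
Product: 16 1-(triethylsilyloxy)propan-2-one
Conditions: Et3SiCl, imidazole, CH2Cl2, 0 °C
Reagents that add atoms: chlorotriethylsilane, CC[Si](Cl)(CC)CC
Why: Standard silylation of a primary alcohol.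

Step 12
Reactants: 16 1-(triethylsilyloxy)propan-2-one; 14 3,5-dimethylfuran-2-carbaldehyde
Product: 19 (E)-4-(3,5-dimethylfuran-2-yl)-1-(triethylsilyloxy)but-3-en-2-one, via aldol 17 (not isolated), via mesylate 18 (not isolated)
Conditions: LiN(iPr)2, THF, −78 °C; 14; then MsCl, Et3N, −78 °C to rt
Reagents that add atoms: none
Why: The kinetic methyl-side lithium enolate adds to the aldehyde, and mesylation with E1cB elimination (aldol condensation) should give the conjugated (E)-enone.

Step 13
Reactants: 12 aldehyde ester; 19 furyl enone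
Product: 21 keto lactone (6S,7S,8S,9S,17R), via hydroxy ester 20 (not isolated)
Conditions: 19, Bu2BOTf, iPr2NEt, CH2Cl2, −78 °C; 12, −78 to 0 °C; pH 7 buffer/MeOH; then PPTS (cat.), CH2Cl2, rt
Reagents that add atoms: none
Why: The (Z)-boron enolate of the α-silyloxy ketone should give the syn aldol (O6 syn to O7), attacking the aldehyde face given by the Felkin–Anh arrangement (C8–OSi anti, approach past the smaller C17 branch, reinforced by 1,3-anti induction from C9–O), and the new 7-OH then closes lactone ring C onto the methyl ester.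

Step 14
Reactants: 21 keto lactone
Product: 22 triene lactone (6R,7S,8S,9S,17R) with C5=CH2
Conditions: Zn, CH2Br2, TiCl4, THF/CH2Cl2, 0 °C to rt
Reagents that add atoms: dibromomethane, BrCBr
Why: Takai–Lombardo methylenation is non-basic (no β-elimination of the lactone oxygen, no C6 epimerisation) and should select the ketone over the lactone.

Step 15
Reactants: 22 triene lactone
Product: 23 allylic alcohol (6R,7S,8S,9S,17R)
Conditions: PPTS (cat.), MeOH/CH2Cl2, 0 °C
Reagents that add atoms: none
Why: Mild acid methanolysis should cleave the secondary triethylsilyl ether at O6 faster than the tertiary triethylsilyl ether at O8 and the tert-butyldimethylsilyl ether at O9.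

Step 16
Reactants: 23 allylic alcohol
Product: 24 allylic chloride (6S,7R,8S,9S,17R)
Conditions: PPh3, hexachloroacetone, CH2Cl2, −20 to 0 °C
Reagents that add atoms: hexachloroacetone, ClC(Cl)(Cl)C(=O)C(Cl)(Cl)Cl
Why: Appel-type chlorination through the alkoxyphosphonium salt under neutral conditions should displace the secondary allylic alcohol by SN2 with inversion, giving the 6S chloride anti to O7.

Step 17
Reactants: 24 allylic chloride
Product: 25 furan triene diol (6S,7R,8R,9S,17R)
Conditions: HF·pyridine, pyridine, THF, 0 °C to rt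
Reagents that add atoms: none
Why: Buffered fluoride removes both remaining silyl ethers without touching the allylic chloride, the lactone or the acid-sensitive dienylfuran.

Step 18
Reactants: 25 furan triene diol
Product: 28 tricyclic dione (1R,6S,7R,8R,9S,10S,14S,17R), via endoperoxide 26 (not isolated), via cis-enedione 27 (not isolated)
Conditions: O2, visible light, tetraphenylporphyrin (cat.), CH2Cl2, −78 °C; Me2S, −78 to 0 °C; then toluene (0.001 M), BHT, 70 °C
Reagents that add atoms: oxygen, O=O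
Why: Proposed new method: singlet oxygen adds [4+2] to the 2,5-dialkylfuran of 25 (by far its most reactive π system), Me2S reduces endoperoxide 26 to cis-enedione 27, and on warming at high dilution 27 should undergo an intramolecular normal-demand Diels–Alder reaction between diene C10=C11–C12=C13 and the doubly acylated C1=C14 bond; the closest known reaction types are furan photooxygenation to cis-enediones and macrocyclising intramolecular Diels–Alder reactions of tethered trienes with doubly activated dienophiles, which close eleven-membered and larger carbocycles, here a ring one atom smaller. Ring A (C1, C10–C14) is closed by the cycloaddition itself, and ring B (C1–C10) closes at the same time in the fused mode because the eight-carbon tether C2–C9 joins dienophile carbon C1 to diene terminus C10, which also fixes the regiochemistry (C1 to C10, C14 to C13). C10 is controlled by the C9 carbinol: allylic 1,3-strain with the C11 methyl holds H9 in the diene plane, the quaternary C8 turns to the far face and the free 9-OH can hydrogen-bond to the C2 carbonyl, so the dienophile adds syn to O9. C1 follows from the tether approaching exo (C2 trans to C9, trans ring fusion, C15 endo), since the endo path would force the enone chain across H9 and the C11 methyl, and C14 follows from the cis geometry of the enedione fixed by the furan (acetyl cis to C2). The step needs exo over endo approach, this diene face, and intra- over intermolecular reaction; these rest on the hydrogen bond, the allylic strain, the rigid (E)-enone and lactone in the tether and the 0.001 M concentration, and the cross-conjugated C3=C4 bond is a much poorer dienophile than the enedione.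

Step 19
Reactants: 28 tricyclic dione
Product: 29 9-acetate of 28
Conditions: Ac2O, pyridine, DMAP (cat.), CH2Cl2, 0 °C to rt
Reagents that add atoms: acetic anhydride, CC(=O)OC(C)=O
Why: Acylation of the secondary 9-OH; the tertiary 8-OH does not react, and the acetate removes a hydroxyl that could direct the next oxidation to the wrong face.

Step 20
Reactants: 29 9-acetate
Product: 31 14-acetoxy 11,12-epoxy 2-ketone (1R,6S,7R,8R,9S,10S,11S,12R,14S,17R), via epoxy ketone 30 (not isolated)
Conditions: mCPBA (excess), NaHCO3, CH2Cl2, 0 °C to rt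
Reagents that add atoms: 3-chloroperoxybenzoic acid, OOC(=O)c1cccc(Cl)c1
Why: The peracid should first epoxidise the only electron-rich alkene C11=C12 from the face cis to H10 (the other face is shielded by the axial C15 methyl and the C9 acetoxy branch, and the dienone and chloro-allyl alkenes are deactivated) to give 30, and then convert the C14 methyl ketone into the acetate by Baeyer–Villiger oxidation with migration of secondary C14 and retention, the conjugated C2 ketone being much less reactive.

Step 21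
Reactants: 31 epoxy keto triester
Product: 32 2-deacetyl target (2S alcohol)
Conditions: NaBH4, CeCl3·7H2O, MeOH, −78 °C
Reagents that add atoms: none
Why: Luche reduction gives 1,2-reduction of the dienone and leaves esters, lactone, epoxide and chloride alone; hydride is expected from the outer face of ring B, away from the substituents on quaternary C1, to give the 2S alcohol.

Step 22
Reactants: 32 2-deacetyl target
Product: 33 target CNP0106406.1
Conditions: Ac2O, pyridine, DMAP (cat.), CH2Cl2, 0 °C to rt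
Reagents that add atoms: acetic anhydride, CC(=O)OC(C)=O
Why: Acetylation of the secondary allylic 2-OH; the tertiary 8-OH stays free.

## Compound list

1 | (E)-3-methylpent-2-en-4-yn-1-ol | OC/C=C(C)/C#C | starting material
2 | (E)-3-methylpenta-2,4-dien-1-ol | OC/C=C(C)/C=C | intermediate
3 | (E)-3-methylpenta-2,4-dienal | O=C/C=C(C)/C=C | intermediate
4 | (R)-4-methyldihydrofuran-2(3H)-one | C[C@H]1COC(=O)C1 | starting material
5 | (3R,4S)-3-hydroxy-4-methyldihydrofuran-2(3H)-one (OH trans to methyl) | C[C@H]1COC(=O)[C@@H]1O | intermediate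
6 | (3R,4S)-4-methyl-3-(triethylsilyloxy)dihydrofuran-2(3H)-one | C[C@H]1COC(=O)[C@@H]1O[Si](CC)(CC)CC | intermediate
7 | (3R,4S)-3-[(1S,2E)-1-hydroxy-3-methylpenta-2,4-dienyl]-4-methyl-3-(triethylsilyloxy)dihydrofuran-2(3H)-one (8R,9S,17S) | C=C/C(C)=C/[C@H](O)[C@]1(O[Si](CC)(CC)CC)[C@@H](C)COC1=O | intermediate
8 | tert-butyldimethylsilyl ether of 7 | C=C/C(C)=C/[C@H](O[Si](C)(C)C(C)(C)C)[C@]1(O[Si](CC)(CC)CC)[C@@H](C)COC1=O | intermediate
9 | (2R,3S,4E)-3-(tert-butyldimethylsilyloxy)-2-[(2S)-1-hydroxypropan-2-yl]-N-methoxy-N,5-dimethyl-2-(triethylsilyloxy)hepta-4,6-dienamide | C=C/C(C)=C/[C@H](O[Si](C)(C)C(C)(C)C)[C@@](O[Si](CC)(CC)CC)(C(=O)N(C)OC)[C@@H](C)CO | intermediate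
10 | (2R,3R,4S,5E)-4-(tert-butyldimethylsilyloxy)-3-[methoxy(methyl)carbamoyl]-2,6-dimethyl-3-(triethylsilyloxy)octa-5,7-dienoic acid | C=C/C(C)=C/[C@H](O[Si](C)(C)C(C)(C)C)[C@@](O[Si](CC)(CC)CC)(C(=O)N(C)OC)[C@@H](C)C(=O)O | intermediate
11 | methyl ester of 10 | C=C/C(C)=C/[C@H](O[Si](C)(C)C(C)(C)C)[C@@](O[Si](CC)(CC)CC)(C(=O)N(C)OC)[C@@H](C)C(=O)OC | intermediate
12 | methyl (2R,3R,4S,5E)-4-(tert-butyldimethylsilyloxy)-3-formyl-2,6-dimethyl-3-(triethylsilyloxy)octa-5,7-dienoate (8R,9S,17R) | C=C/C(C)=C/[C@H](O[Si](C)(C)C(C)(C)C)[C@@](O[Si](CC)(CC)CC)(C=O)[C@@H](C)C(=O)OC | intermediate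
13 | 2,4-dimethylfuran | Cc1cc(C)co1 | starting material
14 | 3,5-dimethylfuran-2-carbaldehyde | Cc1cc(C)c(C=O)o1 | intermediate
15 | hydroxyacetone (1-hydroxypropan-2-one) | CC(=O)CO | starting material
16 | 1-(triethylsilyloxy)propan-2-one | CC(=O)CO[Si](CC)(CC)CC | intermediate
17 | 4-(3,5-dimethylfuran-2-yl)-4-hydroxy-1-(triethylsilyloxy)butan-2-one (racemic) | Cc1cc(C)c(C(O)CC(=O)CO[Si](CC)(CC)CC)o1 | intermediate
18 | methanesulfonate of 17 (racemic) | Cc1cc(C)c(C(OS(C)(=O)=O)CC(=O)CO[Si](CC)(CC)CC)o1 | intermediate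
19 | (E)-4-(3,5-dimethylfuran-2-yl)-1-(triethylsilyloxy)but-3-en-2-one | Cc1cc(C)c(/C=C/C(=O)CO[Si](CC)(CC)CC)o1 | intermediate
20 | open-chain aldol hydroxy ester (6S,7S,8S,9S,17R): C19 methyl ester, free 7-OH, 6- and 8-OSiEt3, 9-OSitBuMe2, C5 ketone | Cc1cc(C)c(/C=C/C(=O)[C@@H](O[Si](CC)(CC)CC)[C@H](O)[C@@](O[Si](CC)(CC)CC)([C@@H](C)C(=O)OC)[C@@H](O[Si](C)(C)C(C)(C)C)/C=C(C)/C=C)o1 | intermediate
21 | keto lactone (6S,7S,8S,9S,17R): ring C closed, C5 ketone, 6- and 8-OSiEt3, 9-OSitBuMe2 | Cc1cc(C)c(/C=C/C(=O)[C@@H](O[Si](CC)(CC)CC)[C@@H]2OC(=O)[C@H](C)[C@@]2(O[Si](CC)(CC)CC)[C@@H](O[Si](C)(C)C(C)(C)C)/C=C(C)/C=C)o1 | intermediate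
22 | triene lactone (6R,7S,8S,9S,17R): as 21 with C5=CH2 | Cc1cc(C)c(/C=C/C(=C)[C@@H](O[Si](CC)(CC)CC)[C@@H]2OC(=O)[C@H](C)[C@@]2(O[Si](CC)(CC)CC)[C@@H](O[Si](C)(C)C(C)(C)C)/C=C(C)/C=C)o1 | intermediate
23 | allylic alcohol (6R,7S,8S,9S,17R): as 22 with free 6-OH | Cc1cc(C)c(/C=C/C(=C)[C@@H](O)[C@@H]2OC(=O)[C@H](C)[C@@]2(O[Si](CC)(CC)CC)[C@@H](O[Si](C)(C)C(C)(C)C)/C=C(C)/C=C)o1 | intermediate
24 | allylic chloride (6S,7R,8S,9S,17R): 6-Cl with inverted configuration | Cc1cc(C)c(/C=C/C(=C)[C@H](Cl)[C@@H]2OC(=O)[C@H](C)[C@@]2(O[Si](CC)(CC)CC)[C@@H](O[Si](C)(C)C(C)(C)C)/C=C(C)/C=C)o1 | intermediate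
25 | furan triene diol (6S,7R,8R,9S,17R): free 8-OH and 9-OH | Cc1cc(C)c(/C=C/C(=C)[C@H](Cl)[C@@H]2OC(=O)[C@H](C)[C@@]2(O)[C@@H](O)/C=C(C)/C=C)o1 | intermediate
26 | furan endoperoxide of 25 (2,3,7-trioxabicyclo[2.2.1]hept-5-ene, bridgeheads unassigned) | CC12OOC(/C=C/C(=C)[C@H](Cl)[C@@H]3OC(=O)[C@H](C)[C@@]3(O)[C@@H](O)/C=C(C)/C=C)(O1)C(C)=C2 | intermediate
27 | cis-enedione (1Z,3E; 6S,7R,8R,9S,17R): CH3CO–CH=C(CH3)–CO–CH=CH–C(=CH2)– chain on C6 | CC(=O)/C=C(C)\C(=O)/C=C/C(=C)[C@H](Cl)[C@@H]1OC(=O)[C@H](C)[C@@]1(O)[C@@H](O)/C=C(C)/C=C | intermediate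
28 | tricyclic dione (1R,6S,7R,8R,9S,10S,14S,17R): rings A, B, C; C2 ketone; 14-acetyl cis to C2; C11=C12; free 8-OH and 9-OH | C=C1/C=C/C(=O)[C@@]2(C)[C@@H](C(C)=O)CC=C(C)[C@@H]2[C@H](O)[C@]2(O)[C@@H](C)C(=O)O[C@H]2[C@H]1Cl | intermediate
29 | 9-acetate of 28 | C=C1/C=C/C(=O)[C@@]2(C)[C@@H](C(C)=O)CC=C(C)[C@@H]2[C@H](OC(C)=O)[C@]2(O)[C@@H](C)C(=O)O[C@H]2[C@H]1Cl | intermediate
30 | 11,12-epoxide of 29 (11S,12R; oxygen cis to H10) | C=C1/C=C/C(=O)[C@@]2(C)[C@@H](C(C)=O)C[C@H]3O[C@@]3(C)[C@@H]2[C@H](OC(C)=O)[C@]2(O)[C@@H](C)C(=O)O[C@H]2[C@H]1Cl | intermediate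
31 | 14-acetoxy 11,12-epoxy 2-ketone (1R,6S,7R,8R,9S,10S,11S,12R,14S,17R) | C=C1/C=C/C(=O)[C@@]2(C)[C@@H](OC(C)=O)C[C@H]3O[C@@]3(C)[C@@H]2[C@H](OC(C)=O)[C@]2(O)[C@@H](C)C(=O)O[C@H]2[C@H]1Cl | intermediate
32 | 2-deacetyl target (2S alcohol) | C=C1/C=C/[C@H](O)[C@@]2(C)[C@@H](OC(C)=O)C[C@H]3O[C@@]3(C)[C@@H]2[C@H](OC(C)=O)[C@]2(O)[C@@H](C)C(=O)O[C@H]2[C@H]1Cl | intermediate
33 | CNP0106406.1 (1R,2S,6S,7R,8R,9S,10S,11S,12R,14S,17R; 3E) | C=C1/C=C/[C@H](OC(C)=O)[C@@]2(C)[C@@H](OC(C)=O)C[C@H]3O[C@@]3(C)[C@@H]2[C@H](OC(C)=O)[C@]2(O)[C@@H](C)C(=O)O[C@H]2[C@H]1Cl | target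

## Step count and risks

Total step count: 22. Longest linear sequence: 17 steps (from 4 through steps 3–9 and 13–22; the same length from 1).

Steps most likely to fail:

1. Step 18 (Proposed new method). What may go wrong: oligomerisation instead of closure of the ten-membered ring, cycloaddition through the endo tether or on the other diene face (wrong ring fusion), or cis-to-trans isomerisation of the enedione before it cyclises. Fallback, known chemistry, setting out from 12 and returning at 28: ring A is made by an intermolecular Diels–Alder reaction and ring B is closed afterwards by Nozaki–Hiyama–Kishi macrocyclisation. Aldehyde 12 is combined as in step 13 with the boron enolate of (E)-4-iodo-1-(triethylsilyloxy)but-3-en-2-one F1 (prepared separately) to give iodo keto lactone F2, and Takai–Lombardo methylenation gives iodo triene F3. Photooxygenation of 13 and Me2S reduction give (Z)-2-methyl-4-oxopent-2-enal F4. F4 should add to the C10–C13 diene of F3 (toluene, 40 °C, or Me2AlCl, −78 °C) to give ring A aldehyde F5: the formyl-bearing carbon bonds to C10 (ortho orientation set by the less hindered formyl activator), anti to quaternary C8, with the formyl group exo as is usual for 2-methyl-2-enals, and the 1-iodo diene is a poor diene. CrCl2 with catalytic NiCl2 (DMSO/THF, high dilution) joins vinyl iodide carbon C3 to the C2 aldehyde to give ten-membered allylic alcohol F6 (either C2 epimer), and Dess–Martin periodinane gives dienone F7. The operations of steps 15 to 17 (PPTS/MeOH to alcohol F8, PPh3/hexachloroacetone to chloride F9, HF·pyridine) then return to 28.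

2. Step 20. What may go wrong: epoxidation from the face cis to the C15 methyl, over-oxidation of the C5 methylene, or a Baeyer–Villiger step too slow to compete.

3. Step 16. What may go wrong: allylic transposition (SN2′ delivery of chloride to C16) or ionisation with loss of configuration at C6. Fallback, setting out from 12 and 14 and returning at 24: the chlorine is brought in with the aldol partner instead of by substitution. Wittig reaction of 14 with 1-chloro-3-(triphenylphosphoranylidene)propan-2-one gives chloro enone F10. Its (E)-dicyclohexylboron enolate (Cy2BCl, Et3N) should add to 12 in an anti-selective aldol reaction (same aldehyde face as in step 13), and the aldolate lactonises to α-chloro keto lactone F11. Tebbe methylenation (Cp2Ti(μ-Cl)(μ-CH2)AlMe2, −40 °C) of the ketone then gives 24 directly.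

Further compounds

F1 | step 18 | (E)-4-iodo-1-(triethylsilyloxy)but-3-en-2-one | I/C=C/C(=O)CO[Si](CC)(CC)CC
F2 | step 18 | iodo keto lactone (analogue of 21 with iodine in place of the furyl group) | I/C=C/C(=O)[C@@H](O[Si](CC)(CC)CC)[C@@H]1OC(=O)[C@H](C)[C@@]1(O[Si](CC)(CC)CC)[C@@H](O[Si](C)(C)C(C)(C)C)/C=C(C)/C=C
F3 | step 18 | iodo triene lactone (C5=CH2) | I/C=C/C(=C)[C@@H](O[Si](CC)(CC)CC)[C@@H]1OC(=O)[C@H](C)[C@@]1(O[Si](CC)(CC)CC)[C@@H](O[Si](C)(C)C(C)(C)C)/C=C(C)/C=C
F4 | step 18 | (Z)-2-methyl-4-oxopent-2-enal | CC(=O)/C=C(C)\C=O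
F5 | step 18 | ring A aldehyde (C1 formyl and methyl, 14-acetyl, vinyl iodide side chain) | O=C[C@@]1(C)[C@@H](C(C)=O)CC=C(C)[C@@H]1[C@H](O[Si](C)(C)C(C)(C)C)[C@]2(O[Si](CC)(CC)CC)[C@@H](C)C(=O)O[C@H]2[C@H](O[Si](CC)(CC)CC)C(=C)/C=C/I
F6 | step 18 | ring B allylic alcohol (2-OH, either epimer; 6-, 8-, 9-silyl ethers) | C=C1/C=C/C(O)[C@@]2(C)[C@@H](C(C)=O)CC=C(C)[C@@H]2[C@H](O[Si](C)(C)C(C)(C)C)[C@]2(O[Si](CC)(CC)CC)[C@@H](C)C(=O)O[C@H]2[C@@H]1O[Si](CC)(CC)CC
F7 | step 18 | tris-silyl dienone (C2 ketone) | C=C1/C=C/C(=O)[C@@]2(C)[C@@H](C(C)=O)CC=C(C)[C@@H]2[C@H](O[Si](C)(C)C(C)(C)C)[C@]2(O[Si](CC)(CC)CC)[C@@H](C)C(=O)O[C@H]2[C@@H]1O[Si](CC)(CC)CC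
F8 | step 18 | 6-alcohol of F7 | C=C1/C=C/C(=O)[C@@]2(C)[C@@H](C(C)=O)CC=C(C)[C@@H]2[C@H](O[Si](C)(C)C(C)(C)C)[C@]2(O[Si](CC)(CC)CC)[C@@H](C)C(=O)O[C@H]2[C@@H]1O
F9 | step 18 | 6-chloride (8,9-bis-silyl ether of 28) | C=C1/C=C/C(=O)[C@@]2(C)[C@@H](C(C)=O)CC=C(C)[C@@H]2[C@H](O[Si](C)(C)C(C)(C)C)[C@]2(O[Si](CC)(CC)CC)[C@@H](C)C(=O)O[C@H]2[C@H]1Cl
F10 | step 16 | (E)-1-chloro-4-(3,5-dimethylfuran-2-yl)but-3-en-2-one | Cc1cc(C)c(/C=C/C(=O)CCl)o1
F11 | step 16 | α-chloro keto lactone (6R,7R,8S,9S,17R) | Cc1cc(C)c(/C=C/C(=O)[C@H](Cl)[C@@H]2OC(=O)[C@H](C)[C@@]2(O[Si](CC)(CC)CC)[C@@H](O[Si](C)(C)C(C)(C)C)/C=C(C)/C=C)o1
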